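The route rests on cutting C5–C5a (1-benzoxepine numbering). With C9a raised to the carbonyl level, the ring B segment O1–C9a–C5a–C5–C4=C3 is a Claisen retron. The bond is therefore made by a ring-expanding [3,3] shift. Methylenation of a five-membered vinyl carbonate gives a cyclic ketene acetal that rearranges to a seven-membered lactone, which closes the ring and fixes the Z C3=C4 alkene in one operation. The lactone then serves as a geometric template. Its α-metallated enol ether is opened stereospecifically to a (2Z,5E)-trienol, whose enantioselective bromonium cascade builds ring A and re-closes ring B. C2 is completed last by oxidation, bromomethyl addition and hydride delivery anti to the angular methyl.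

Key step: step 2

Assumption: the (R)-configured catalyst of step 6 is taken to deliver bromine to the alkene face that leads to 7S. If the sense of induction is opposite, its antipode is used.

Step 1
Reactants: 1 2-methyl-2-vinyloxirane (racemic isoprene monoxide)
Product: 2 4-methyl-4-vinyl-1,3-dioxolan-2-one (racemic)
Conditions: CO2 (1 atm), Pd(PPh3)4 (2 mol %), THF, 0 °C to rt
Reagents that add atoms: carbon dioxide, O=C=O
Why: Zerovalent-palladium-catalysed CO2 insertion into a vinyl epoxide should proceed by π-allyl alkoxide formation, carboxylation and closure at the tertiary terminus; the stereocentre is irrelevant because step 2 destroys it.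

Step 2
Reactants: 2 4-methyl-4-vinyl-1,3-dioxolan-2-one
Product: 4 6-methyl-4,7-dihydrooxepin-2(3H)-one, via cyclic ketene acetal 3 (not isolated)
Conditions: Cp2TiMe2 (1.1 equiv), toluene, 100 °C, dark
Reagents that add atoms: dimethyltitanocene, [CH3-].[CH3-].[Ti+4].c1cc[cH-]c1.c1cc[cH-]c1
Why: Cp2TiMe2 loses methane to give Cp2Ti=CH2, which methylenates the carbonate C=O through an oxatitanacyclobutane to the 2-methylene-1,3-dioxolane 3, an allyl vinyl ether (CH2=C–O–C(Me)–CH=CH2) that undergoes a concerted [3,3] Claisen shift at the reaction temperature. The closest known reaction type is the tandem Petasis methylenation/Claisen ring expansion of vinyl-substituted cyclic carbonates to medium-ring lactones. The seven-membered ring closes by ring expansion (five to seven) through a boat-like bicyclic transition state, in which the C–C bond between the new methylene carbon (future C5a) and the vinyl terminus (future C5) forms as the tertiary allylic C–O bond breaks. No stereocentre is created; the element that is set is the alkene geometry, which the seven-membered ring forces to be Z (CH2O and ring CH2 cis). The step needs mono-methylenation: the tertiary allylic C–O bond makes the shift fast, and limiting the titanium reagent to about one equivalent should keep the product lactone from being methylenated in turn.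

Step 3
Reactants: 4 6-methyl-4,7-dihydrooxepin-2(3H)-one
Product: 5 6-methyl-4,7-dihydrooxepin-2-yl diphenyl phosphate
Conditions: KN(SiMe3)2, (PhO)2P(O)Cl, HMPA, THF, −78 °C, kept below 0 °C
Reagents that add atoms: diphenyl chlorophosphate, O=P(Cl)(Oc1ccccc1)Oc1ccccc1
Why: Kinetic lactone enolisation and O-phosphorylation (ketene acetal phosphate formation) can only occur at C3, and the cold handling is meant to suppress [3,3] ring contraction of this allyl ketene acetal.

Step 4
Reactants: 5 6-methyl-4,7-dihydrooxepin-2-yl diphenyl phosphate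
Product: 6 trimethyl(6-methyl-4,7-dihydrooxepin-2-yl)stannane
Conditions: (Me3Sn)2, Pd2(dba)3 (5 mol %), AsPh3, LiCl, THF, 20 °C
Reagents that add atoms: hexamethyldistannane, C[Sn](C)(C)[Sn](C)(C)C
Why: Stille-type stannylation of a ketene acetal phosphate replaces the C–OP bond by C–Sn with retention, and the weakly bound arsine ligand should allow reaction at room temperature.

Step 5
Reactants: 6 trimethyl(6-methyl-4,7-dihydrooxepin-2-yl)stannane; 7 5-bromo-2-methylpent-2-ene
Product: 12 (2Z,5E)-2,6,10-trimethylundeca-2,5,9-trien-1-ol, via 2-lithio enol ether 8 (not isolated), via homoprenylmagnesium bromide 9 (not isolated), via mixed lithium cuprate 10 (not isolated), via alkenylcopper alkoxide 11 (not isolated)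
Conditions: 7, Mg, THF; CuBr·SMe2, −40 °C; 6, n-BuLi, THF, −78 °C, cannulated in; −78 °C to rt; MeI, HMPA, 0 °C; aq NH4Cl
Reagents that add atoms: iodomethane, CI
Why: After tin–lithium exchange and cuprate formation, a 1,2-metallate rearrangement of the α-alkoxyalkenyl cuprate moves the homoprenyl group from copper to the sp2 carbon with inversion as the ring alkoxide leaves, so copper (then methyl, by retentive alkylation) ends cis to the C5 methylene and the new trisubstituted alkene is E.

Step 6
Reactants: 12 (2Z,5E)-2,6,10-trimethylundeca-2,5,9-trien-1-ol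
Product: 13 (5aS,7S,9aS)-7-bromo-3,6,6,9a-tetramethyl-2,5,5a,6,7,8,9,9a-octahydro-1-benzoxepine
Conditions: 1,3-dibromo-5,5-dimethylhydantoin (0.55 equiv), (R)-BINOL-derived thiophosphoramide catalyst (10 mol %), toluene–CH2Cl2, −78 °C
Reagents that add atoms: 1,3-dibromo-5,5-dimethylhydantoin, CC1(C)N(Br)C(=O)N(Br)C1=O
Why: In this catalytic enantioselective bromonium-induced polyene cyclisation the chiral Lewis base–Br+ complex selects one face of the most electron-rich terminal alkene (sets C7), and chair-like antiperiplanar addition across the E alkene with capture of the C9a cation by the hydroxyl sets equatorial Br, axial 5a-H and axial 9a-methyl (trans fusion).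

Step 7
Reactants: 13 (5aS,7S,9aS)-7-bromo-3,6,6,9a-tetramethyl-2,5,5a,6,7,8,9,9a-octahydro-1-benzoxepine
Product: 14 (5aS,7S,9aS)-7-bromo-3,6,6,9a-tetramethyl-5a,6,7,8,9,9a-hexahydro-1-benzoxepin-2(5H)-one
Conditions: CrO3, 3,5-dimethylpyrazole, CH2Cl2, −20 °C
Reagents that add atoms: chromium trioxide, O=[Cr](=O)=O
Why: In this allylic oxidation the C2 methylene is both allylic and α to oxygen, hence the most hydridic C–H, so the unsaturated lactone should form without touching a stereocentre or the secondary bromide.

Step 8
Reactants: 14 (5aS,7S,9aS)-7-bromo-3,6,6,9a-tetramethyl-5a,6,7,8,9,9a-hexahydro-1-benzoxepin-2(5H)-one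
Product: 15 (5aS,7S,9aS)-7-bromo-2-(bromomethyl)-3,6,6,9a-tetramethyl-2,5,5a,6,7,8,9,9a-octahydro-1-benzoxepin-2-ol (lactol, both C2 epimers)
Conditions: CH2Br2, n-BuLi, THF–Et2O, −78 °C; AcOH quench at −78 °C
Reagents that add atoms: dibromomethane, BrCBr
Why: In this halomethyllithium (carbenoid) addition to a lactone, LiCH2Br made in situ adds 1,2 and the tetrahedral alkoxide should survive at −78 °C until the acid quench, so over-addition is avoided and C2 is fixed in the next step.

Step 9
Reactants: 15 (5aS,7S,9aS)-7-bromo-2-(bromomethyl)-3,6,6,9a-tetramethyl-2,5,5a,6,7,8,9,9a-octahydro-1-benzoxepin-2-ol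
Product: 17 palisadin B, (2R,5aS,7S,9aS)-7-bromo-2-(bromomethyl)-3,6,6,9a-tetramethyl-2,5,5a,6,7,8,9,9a-octahydro-1-benzoxepine, via conjugated oxocarbenium ion 16 (not isolated)
Conditions: Et3SiH, BF3·OEt2, CH2Cl2, −78 to −20 °C
Reagents that add atoms: none
Why: In this ionic reduction of a lactol (Lewis acid/silane), BF3 ionises 15 to 16 and Et3SiH should attack C2 from the face opposite the axial C9a methyl, placing H anti and CH2Br syn to that methyl (2R).

Compound list
1 | 2-methyl-2-vinyloxirane (racemic) | CC1(C=C)CO1 | starting material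
2 | 4-methyl-4-vinyl-1,3-dioxolan-2-one (racemic) | CC1(C=C)COC(=O)O1 | intermediate
3 | 4-methyl-2-methylidene-4-vinyl-1,3-dioxolane (racemic, not isolated) | C=C1OCC(C)(C=C)O1 | intermediate
4 | 6-methyl-4,7-dihydrooxepin-2(3H)-one | CC1=CCCC(=O)OC1 | intermediate
5 | 6-methyl-4,7-dihydrooxepin-2-yl diphenyl phosphate | CC1=CCC=C(OP(=O)(Oc2ccccc2)Oc2ccccc2)OC1 | intermediate
6 | trimethyl(6-methyl-4,7-dihydrooxepin-2-yl)stannane | CC1=CCC=C([Sn](C)(C)C)OC1 | intermediate
7 | 5-bromo-2-methylpent-2-ene | CC(C)=CCCBr | starting material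
8 | (6-methyl-4,7-dihydrooxepin-2-yl)lithium (not isolated) | [Li]C1=CCC=C(C)CO1 | intermediate
9 | (4-methylpent-3-en-1-yl)magnesium bromide (not isolated) | CC(C)=CCC[Mg]Br | intermediate
10 | lithium (4-methylpent-3-en-1-yl)(6-methyl-4,7-dihydrooxepin-2-yl)cuprate (not isolated) | [Li+].CC(C)=CCC[Cu-]C1=CCC=C(C)CO1 | intermediate
11 | lithium alkoxide of the ring-opened alkenylcopper, Cu cis to the C5 methylene, 2Z alkene retained (not isolated) | [Li+].[O-]C/C(C)=C\C/C=C(\[Cu])CCC=C(C)C | intermediate
12 | (2Z,5E)-2,6,10-trimethylundeca-2,5,9-trien-1-ol | OC/C(C)=C\C/C=C(\C)CCC=C(C)C | intermediate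
13 | (5aS,7S,9aS)-7-bromo-3,6,6,9a-tetramethyl-2,5,5a,6,7,8,9,9a-octahydro-1-benzoxepine | CC1=CC[C@H]2C(C)(C)[C@@H](Br)CC[C@]2(C)OC1 | intermediate
14 | (5aS,7S,9aS)-7-bromo-3,6,6,9a-tetramethyl-5a,6,7,8,9,9a-hexahydro-1-benzoxepin-2(5H)-one | CC1=CC[C@H]2C(C)(C)[C@@H](Br)CC[C@]2(C)OC1=O | intermediate
15 | (5aS,7S,9aS)-7-bromo-2-(bromomethyl)-3,6,6,9a-tetramethyl-2,5,5a,6,7,8,9,9a-octahydro-1-benzoxepin-2-ol (C2 epimers) | CC1=CC[C@H]2C(C)(C)[C@@H](Br)CC[C@]2(C)OC1(O)CBr | intermediate
16 | (5aS,7S,9aS)-7-bromo-2-(bromomethyl)-3,6,6,9a-tetramethyl-5,5a,6,7,8,9-hexahydro-9aH-1-benzoxepin-1-ium (not isolated) | CC1=CC[C@H]2C(C)(C)[C@@H](Br)CC[C@]2(C)[O+]=C1CBr | intermediate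
17 | palisadin B, (2R,5aS,7S,9aS) | CC1=CC[C@H]2C(C)(C)[C@@H](Br)CC[C@]2(C)O[C@H]1CBr | target

Total step count: 9. Longest linear sequence: 9 steps (from 1); 7 enters at step 5.

Steps most likely to fail

Step 6. Enantiofacial discrimination at the remote terminal alkene may be poor, and simple bromoetherification of the central alkene may run ahead of the cascade. The fallback sets out from 12 and returns at 13. Compound 12 is cyclised with a chiral bis(oxazoline) complex of Hg(OTf)2 in MeNO2 through the same chair-like cascade. A NaCl work-up gives [(5aS,7S,9aS)-3,6,6,9a-tetramethyl-2,5,5a,6,7,8,9,9a-octahydro-1-benzoxepin-7-yl]mercury chloride F1. Bromodemercuration with Br2 and LiBr in pyridine then converts the equatorial C–Hg bond into the equatorial C–Br bond of 13.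

Step 5. Proton transfer from the bis-allylic ring CH2 to the alkenyl-metal centre, or a sluggish 1,2-shift in the seven-membered ring, may erode the ring opening. The fallback sets out from 6 (through 8) and returns at 12.
- Grignard reagent 9 is borylated with i-PrOBpin to 4,4,5,5-tetramethyl-2-(4-methylpent-3-en-1-yl)-1,3,2-dioxaborolane F2.
- Addition of 8 gives the lithium boronate complex F3.
- Activation of the ring oxygen with Me3SiOTf triggers the same invertive 1,2-migration. After work-up this gives (2Z,5E)-2,10-dimethyl-6-(4,4,5,5-tetramethyl-1,3,2-dioxaborolan-2-yl)undeca-2,5,9-trien-1-ol F4.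
- Suzuki–Miyaura methylation (MeI, PdCl2(dppf), K3PO4, DMF) replaces boron by methyl with retention to give 12.

Step 4. The ketene acetal phosphate may undergo thermal [3,3] ring contraction to a vinylcyclopropane before palladium inserts. The fallback sets out from 4 and returns at 8, and avoids any ketene acetal. Reduction with i-Bu2AlH at −78 °C gives 6-methyl-2,3,4,7-tetrahydrooxepin-2-ol F5. Mesylation and elimination (MsCl, Et3N) give 6-methyl-4,7-dihydrooxepine F6. Direct α-deprotonation of this enol ether with t-BuLi in THF at −78 °C then gives 8.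

Further compounds
F1 | step 6 | [(5aS,7S,9aS)-3,6,6,9a-tetramethyl-2,5,5a,6,7,8,9,9a-octahydro-1-benzoxepin-7-yl]mercury chloride | CC1=CC[C@H]2C(C)(C)[C@@H]([Hg]Cl)CC[C@]2(C)OC1
F2 | step 5 | 4,4,5,5-tetramethyl-2-(4-methylpent-3-en-1-yl)-1,3,2-dioxaborolane | CC(C)=CCCB1OC(C)(C)C(C)(C)O1
F3 | step 5 | lithium boronate complex of F2 with 8 | [Li+].CC(C)=CCC[B-]1(OC(C)(C)C(C)(C)O1)C1=CCC=C(C)CO1
F4 | step 5 | (2Z,5E)-2,10-dimethyl-6-(4,4,5,5-tetramethyl-1,3,2-dioxaborolan-2-yl)undeca-2,5,9-trien-1-ol (boron cis to the C5 methylene) | OC/C(C)=C\C/C=C(\B1OC(C)(C)C(C)(C)O1)CCC=C(C)C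
F5 | step 4 | 6-methyl-2,3,4,7-tetrahydrooxepin-2-ol | CC1=CCCC(O)OC1
F6 | step 4 | 6-methyl-4,7-dihydrooxepine | CC1=CCC=COC1
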